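**Plan**
- Cuts: after removal of the five silyl ethers, ring C is opened at C2–C3. Further cuts are C8–C1'' (chain to ring A), O1–C2 (ring B benzyl unit to ring A) and C2''–C3'' inside the chain.
- Enabling feature: C2 of ring C is a benzylic carbon attached to O1, and C3 lies next to the C4 ketone. C2–C3 can therefore form when a carbenoid at C3 inserts into a C–H bond of a ring B benzyl ether on the C8a oxygen.
- Forward: rings A and B are bought as aromatic compounds. Ring B is attached to the C8a oxygen, the C10 chain is coupled to C8, the acetyl group becomes a diazo ketone, and ring C closes last.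
- Stereochemistry: C2'' comes from a deconjugative Evans alkylation controlled by (S)-4-benzyl-2-oxazolidinone. C2 comes from the chiral dirhodium carboxylate in the ring closure, and a wrong C2 epimer would be a separable diastereomer.

Key step: step 14

Remark: the chain has ten carbons and a single CH2 between C8 and its stereocentre. Cleaving the ring double bond of limonene and adding a methyl nucleophile would give eleven carbons and two such CH2 groups, so the chain is built by auxiliary-controlled alkylation instead.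
Remark: which antipode of the tert-leucinate catalyst leads to 2S is not asserted. Both are equally accessible, and the choice would be settled by checking the C2 configuration on the cyclised product before deprotection.

Step 1
Reactants: 1 (S)-4-benzyl-1,3-oxazolidin-2-one; 2 3-methylbut-2-enoyl chloride
Product: 4 (4S)-4-benzyl-3-(3-methylbut-2-enoyl)-1,3-oxazolidin-2-one, via lithium oxazolidinide 3 (not isolated)
Conditions: n-BuLi, THF, −78 °C; then 2, −78 to 0 °C
Reagents that add atoms: none
Why: N-acylation of the lithiated oxazolidinone with an acid chloride is the standard entry to Evans imides, and prior deprotonation avoids the amine-induced vinylketene pathway that would deconjugate the acyl group.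

Step 2
Reactants: 4 (4S)-4-benzyl-3-(3-methylbut-2-enoyl)-1,3-oxazolidin-2-one; 5 1-bromo-3-methylbut-2-ene (prenyl bromide)
Product: 7 (4S)-4-benzyl-3-[(2S)-5-methyl-2-(prop-1-en-2-yl)hex-4-enoyl]-1,3-oxazolidin-2-one, via sodium dienolate 6 (not isolated)
Conditions: NaN(SiMe3)2, THF, −78 °C; then 5, −78 to −30 °C; AcOH quench at low temperature
Reagents that add atoms: none
Why: in this deconjugative Evans asymmetric alkylation, γ-deprotonation of the s-cis enoyl imide gives the chelated Z-dienolate 6, which takes the allylic bromide at its α-carbon on the face opposite the benzyl group, so the isopropenyl group appears and the stereocentre is set as 2S (it becomes 2''R once the carbonyl carbon is a CH2 bonded to ring A).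

Step 3
Reactants: 7 (4S)-4-benzyl-3-[(2S)-5-methyl-2-(prop-1-en-2-yl)hex-4-enoyl]-1,3-oxazolidin-2-one
Product: 8 (4S)-4-benzyl-3-{(2S)-2-[(3,3-dimethyloxiran-2-yl)methyl]-3-methylbut-3-enoyl}-1,3-oxazolidin-2-one (both epoxide epimers)
Conditions: mCPBA (1.0 equiv), NaHCO3, CH2Cl2, −10 to 0 °C
Reagents that add atoms: 3-chloroperoxybenzoic acid, O=C(OO)c1cccc(Cl)c1
Why: Prilezhaev epoxidation follows alkene nucleophilicity, so one equivalent of peracid should take the trisubstituted double bond and leave the 1,1-disubstituted isopropenyl group next to the imide, and the new epoxide centre vanishes in step 4, so both epimers serve.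

Step 4
Reactants: 8 epoxy imide
Product: 9 (2S)-5-methyl-2-(prop-1-en-2-yl)hexane-1,5-diol
Conditions: LiAlH4, THF, 0 °C to rt; H2O/aq NaOH work-up
Reagents that add atoms: none
Why: hydride reduction with LiAlH4 does two jobs in one flask, reductive removal of the auxiliary to the primary alcohol and SN2 opening of the epoxide at its less substituted carbon to the tertiary alcohol, and afterwards the stereocentre is no longer enolisable.

Step 5
Reactants: 9 (2S)-5-methyl-2-(prop-1-en-2-yl)hexane-1,5-diol
Product: 10 (5S)-6-iodo-2-methyl-5-(prop-1-en-2-yl)hexan-2-ol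
Conditions: I2, PPh3, imidazole, CH2Cl2, 0 °C
Reagents that add atoms: iodine, II
Why: Appel-type iodination (Garegg–Samuelsson conditions) proceeds by SN2 displacement of an alkoxyphosphonium ion and therefore takes only the primary hydroxyl group, the tertiary one being too hindered to be activated.

Step 6
Reactants: 10 (5S)-6-iodo-2-methyl-5-(prop-1-en-2-yl)hexan-2-ol
Product: 11 triethyl{[(5S)-6-iodo-2-methyl-5-(prop-1-en-2-yl)hexan-2-yl]oxy}silane
Conditions: Et3SiOTf, 2,6-lutidine, CH2Cl2, −78 to 0 °C
Reagents that add atoms: triethylsilyl trifluoromethanesulfonate, CC[Si](CC)(CC)OS(=O)(=O)C(F)(F)F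
Why: silylation with a silyl triflate and a hindered pyridine base is the usual way to cap a tertiary alcohol, and it removes the O–H bond that would otherwise quench the zinc reagent and trap the carbenoid.

Step 7
Reactants: 12 2,4,6-trihydroxyacetophenone
Product: 13 1-[2-hydroxy-4,6-bis(triisopropylsilyloxy)phenyl]ethan-1-one
Conditions: i-Pr3SiCl (2.1 equiv), imidazole, DMF, 0 °C to rt (12 dried beforehand)
Reagents that add atoms: chlorotriisopropylsilane, CC(C)[Si](Cl)(C(C)C)C(C)C
Why: in this phenol silylation the 4-OH and one of the two equivalent ortho-OH groups react, while the last hydroxyl is hydrogen-bonded to the acetyl group and shielded, so the reaction should stop at the bis-ether.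

Step 8
Reactants: 13 1-[2-hydroxy-4,6-bis(triisopropylsilyloxy)phenyl]ethan-1-one
Product: 14 1-[2-hydroxy-3-iodo-4,6-bis(triisopropylsilyloxy)phenyl]ethan-1-one
Conditions: NIS (1.0 equiv), CH2Cl2, 0 °C to rt, dark
Reagents that add atoms: N-iodosuccinimide, O=C1CCC(=O)N1I
Why: in this electrophilic aromatic iodination C3 is ortho to the free phenol and has only one silyl ether beside it, whereas C5 lies between two triisopropylsilyloxy groups, so the halogen should enter at C3, the future C8.

Step 9
Reactants: 15 2,4-dihydroxybenzaldehyde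
Product: 16 2,4-bis(triisopropylsilyloxy)benzaldehyde
Conditions: i-Pr3SiOTf (2.3 equiv), 2,6-lutidine, CH2Cl2, 0 °C to rt
Reagents that add atoms: triisopropylsilyl trifluoromethanesulfonate, CC(C)[Si](OS(=O)(=O)C(F)(F)F)(C(C)C)C(C)C
Why: the silyl triflate is reactive enough to silylate the hydrogen-bonded 2-OH as well as the 4-OH, a routine exhaustive phenol silylation.

Step 10
Reactants: 16 2,4-bis(triisopropylsilyloxy)benzaldehyde
Product: 17 [2,4-bis(triisopropylsilyloxy)phenyl]methanol
Conditions: NaBH4, THF/MeOH, 0 °C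
Reagents that add atoms: none
Why: this is a borohydride reduction of an aromatic aldehyde, in which the low temperature, the protic medium and the bulk of the triisopropylsilyl group should prevent migration of the ortho silyl group to the new alkoxide.

Step 11
Reactants: 14 1-[2-hydroxy-3-iodo-4,6-bis(triisopropylsilyloxy)phenyl]ethan-1-one; 17 [2,4-bis(triisopropylsilyloxy)phenyl]methanol
Product: 18 1-{2-[2,4-bis(triisopropylsilyloxy)benzyloxy]-3-iodo-4,6-bis(triisopropylsilyloxy)phenyl}ethan-1-one
Conditions: PPh3, DIAD, THF, 0 °C to rt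
Reagents that add atoms: none
Why: in this Mitsunobu etherification the acyl- and iodo-substituted phenol is acidic enough to protonate the betaine and the primary electron-rich benzylic alkoxyphosphonium ion is a very reactive electrophile, so O1–C2 forms without an unstable benzylic halide.

Step 12
Reactants: 11 triethyl{[(5S)-6-iodo-2-methyl-5-(prop-1-en-2-yl)hexan-2-yl]oxy}silane; 18 iodoaryl benzyl ether
Product: 20 1-{2-[2,4-bis(triisopropylsilyloxy)benzyloxy]-3-[(2R)-5-methyl-2-(prop-1-en-2-yl)-5-(triethylsilyloxy)hexyl]-4,6-bis(triisopropylsilyloxy)phenyl}ethan-1-one, via alkylzinc iodide 19 (not isolated)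
Conditions: 11, Zn dust (activated with BrCH2CH2Br and Me3SiCl), LiCl, THF, 40 °C; then 18, Pd(OAc)2 (5 mol %), SPhos (10 mol %), THF, 50 °C
Reagents that add atoms: none
Why: in this Negishi sp3–sp2 cross-coupling, zinc insertion into the primary iodide gives 19, which tolerates the ketone and silyl ethers, and the bulky electron-rich biarylphosphine speeds oxidative addition of zerovalent palladium to the hindered aryl iodide and reductive elimination ahead of β-hydride elimination, so the centre β to the metal stays untouched.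

Step 13
Reactants: 20 aryl methyl ketone
Product: 23 2-diazo-1-{2-[2,4-bis(triisopropylsilyloxy)benzyloxy]-3-[(2R)-5-methyl-2-(prop-1-en-2-yl)-5-(triethylsilyloxy)hexyl]-4,6-bis(triisopropylsilyloxy)phenyl}ethan-1-one, via lithium enolate 21 (not isolated), via trifluoroacetyl ketone 22 (not isolated)
Conditions: LiN(SiMe3)2, THF, −78 °C; CF3CO2CH2CF3, −78 °C; AcOH; then MsN3, Et3N, H2O, MeCN, rt
Reagents that add atoms: methanesulfonyl azide, CS(=O)(=O)N=[N+]=[N-]
Why: in this detrifluoroacetylative (Regitz-type deacylative) diazo transfer, the kinetic enolate 21 is acylated to 22, whose activated methylene accepts the diazo group from the sulfonyl azide, and loss of the trifluoroacetyl group leaves the terminal diazo ketone under conditions that spare every silyl ether.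

Step 14
Reactants: 23 diazo ketone
Product: 24 (2S)-2-[2,4-bis(triisopropylsilyloxy)phenyl]-8-[(2R)-5-methyl-2-(prop-1-en-2-yl)-5-(triethylsilyloxy)hexyl]-5,7-bis(triisopropylsilyloxy)-2,3-dihydro-4H-chromen-4-one
Conditions: Rh2(PTTL)4 (2 mol %, the antipode that furnishes 2S), CH2Cl2, 0 °C, slow addition of 23 by syringe pump, high dilution
Reagents that add atoms: none
Why: Rh2(PTTL)4, dirhodium tetrakis(N-phthaloyl-tert-leucinate), displaces N2 from 23 to give an electrophilic divalent-rhodium carbenoid at C3, which inserts into one benzylic C–H bond of the O1–CH2–aryl group through a concerted, asynchronous three-centre transition state with hydride-transfer character and so forms C2–C3. The closest known reaction type is the enantioselective intramolecular C–H insertion of 2-alkoxyaryl α-diazo ketones next to the ether oxygen, which gives chroman-4-ones under chiral dirhodium carboxylates. Ring C closes as a six-membered ring by 1,6-insertion, since the usual 1,5-position is O1 itself and carries no hydrogen. C2 is set by the chiral pocket of the four phthalimido-tert-leucinate ligands, which tells the two benzylic hydrogens apart; the distant C2'' centre should have little say, and any 2R product is a diastereomer that chromatography should remove. The step needs insertion to outrun attack of O1 on the carbenoid (oxonium ylide, then Stevens [1,2]-shift of the benzyl group to a benzofuran-3-one): O1 is a weakly basic aryl ether oxygen wedged between the acyl group and the C8 chain, while the C–H bond is activated by O1 and by the two donor oxygens of ring B. All other oxygens carry silyl groups or a fully substituted carbon, so no second O–CH or O–H site is within reach, and slow addition at high dilution holds back carbene dimerisation and intermolecular cyclopropanation of the isopropenyl group.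

Step 15
Reactants: 24 fully silylated flavanone
Product: 25 norkurarinol, (2S)-2-(2,4-dihydroxyphenyl)-5,7-dihydroxy-8-[(2R)-5-hydroxy-5-methyl-2-(prop-1-en-2-yl)hexyl]-2,3-dihydro-4H-chromen-4-one
Conditions: Bu4NF/AcOH (1:1, excess), THF, 0 °C to rt
Reagents that add atoms: none
Why: fluoride-mediated desilylation cleaves the four aryl silyl ethers and the tertiary triethylsilyl ether, and the acetic acid buffer keeps the phenoxide concentration low, so it avoids both retro-oxa-Michael opening of ring C (which would epimerise C2) and acid-induced reactions of the isopropenyl group and tertiary alcohol.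

**Compound list**
1 | (S)-4-benzyl-1,3-oxazolidin-2-one | O=C1N[C@@H](Cc2ccccc2)CO1 | starting material
2 | 3-methylbut-2-enoyl chloride | CC(C)=CC(=O)Cl | starting material
3 | lithium (4S)-4-benzyl-2-oxo-1,3-oxazolidin-3-ide | [Li+].O=C1[N-][C@@H](Cc2ccccc2)CO1 | intermediate
4 | (4S)-4-benzyl-3-(3-methylbut-2-enoyl)-1,3-oxazolidin-2-one | CC(C)=CC(=O)N1C(=O)OC[C@@H]1Cc1ccccc1 | intermediate
5 | 1-bromo-3-methylbut-2-ene | CC(C)=CCBr | starting material
6 | sodium (1Z)-1-[(4S)-4-benzyl-2-oxo-1,3-oxazolidin-3-yl]-3-methylbuta-1,3-dien-1-olate | [Na+].C=C(C)/C=C(\[O-])N1C(=O)OC[C@@H]1Cc1ccccc1 | intermediate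
7 | (4S)-4-benzyl-3-[(2S)-5-methyl-2-(prop-1-en-2-yl)hex-4-enoyl]-1,3-oxazolidin-2-one | C=C(C)[C@H](CC=C(C)C)C(=O)N1C(=O)OC[C@@H]1Cc1ccccc1 | intermediate
8 | (4S)-4-benzyl-3-{(2S)-2-[(3,3-dimethyloxiran-2-yl)methyl]-3-methylbut-3-enoyl}-1,3-oxazolidin-2-one, epoxide carbon as both epimers | C=C(C)[C@H](CC1OC1(C)C)C(=O)N1C(=O)OC[C@@H]1Cc1ccccc1 | intermediate
9 | (2S)-5-methyl-2-(prop-1-en-2-yl)hexane-1,5-diol | C=C(C)[C@H](CCC(C)(C)O)CO | intermediate
10 | (5S)-6-iodo-2-methyl-5-(prop-1-en-2-yl)hexan-2-ol | C=C(C)[C@H](CCC(C)(C)O)CI | intermediate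
11 | triethyl{[(5S)-6-iodo-2-methyl-5-(prop-1-en-2-yl)hexan-2-yl]oxy}silane | C=C(C)[C@H](CCC(C)(C)O[Si](CC)(CC)CC)CI | intermediate
12 | 2,4,6-trihydroxyacetophenone | CC(=O)c1c(O)cc(O)cc1O | starting material
13 | 1-[2-hydroxy-4,6-bis(triisopropylsilyloxy)phenyl]ethan-1-one | CC(=O)c1c(O)cc(O[Si](C(C)C)(C(C)C)C(C)C)cc1O[Si](C(C)C)(C(C)C)C(C)C | intermediate
14 | 1-[2-hydroxy-3-iodo-4,6-bis(triisopropylsilyloxy)phenyl]ethan-1-one | CC(=O)c1c(O)c(I)c(O[Si](C(C)C)(C(C)C)C(C)C)cc1O[Si](C(C)C)(C(C)C)C(C)C | intermediate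
15 | 2,4-dihydroxybenzaldehyde | O=Cc1ccc(O)cc1O | starting material
16 | 2,4-bis(triisopropylsilyloxy)benzaldehyde | O=Cc1ccc(O[Si](C(C)C)(C(C)C)C(C)C)cc1O[Si](C(C)C)(C(C)C)C(C)C | intermediate
17 | [2,4-bis(triisopropylsilyloxy)phenyl]methanol | OCc1ccc(O[Si](C(C)C)(C(C)C)C(C)C)cc1O[Si](C(C)C)(C(C)C)C(C)C | intermediate
18 | 1-{2-[2,4-bis(triisopropylsilyloxy)benzyloxy]-3-iodo-4,6-bis(triisopropylsilyloxy)phenyl}ethan-1-one | CC(=O)c1c(OCc2ccc(O[Si](C(C)C)(C(C)C)C(C)C)cc2O[Si](C(C)C)(C(C)C)C(C)C)c(I)c(O[Si](C(C)C)(C(C)C)C(C)C)cc1O[Si](C(C)C)(C(C)C)C(C)C | intermediate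
19 | [(2S)-5-methyl-2-(prop-1-en-2-yl)-5-(triethylsilyloxy)hexyl]zinc iodide | C=C(C)[C@H](CCC(C)(C)O[Si](CC)(CC)CC)C[Zn]I | intermediate
20 | 1-{2-[2,4-bis(triisopropylsilyloxy)benzyloxy]-3-[(2R)-5-methyl-2-(prop-1-en-2-yl)-5-(triethylsilyloxy)hexyl]-4,6-bis(triisopropylsilyloxy)phenyl}ethan-1-one | C=C(C)[C@H](CCC(C)(C)O[Si](CC)(CC)CC)Cc1c(O[Si](C(C)C)(C(C)C)C(C)C)cc(O[Si](C(C)C)(C(C)C)C(C)C)c(C(C)=O)c1OCc1ccc(O[Si](C(C)C)(C(C)C)C(C)C)cc1O[Si](C(C)C)(C(C)C)C(C)C | intermediate
21 | lithium enolate of 20 (lithium 1-arylethen-1-olate) | C=C(C)[C@H](CCC(C)(C)O[Si](CC)(CC)CC)Cc1c(O[Si](C(C)C)(C(C)C)C(C)C)cc(O[Si](C(C)C)(C(C)C)C(C)C)c(C(=C)[O-])c1OCc1ccc(O[Si](C(C)C)(C(C)C)C(C)C)cc1O[Si](C(C)C)(C(C)C)C(C)C.[Li+] | intermediate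
22 | 4,4,4-trifluoro-1-aryl-butane-1,3-dione (aryl as in 20) | C=C(C)[C@H](CCC(C)(C)O[Si](CC)(CC)CC)Cc1c(O[Si](C(C)C)(C(C)C)C(C)C)cc(O[Si](C(C)C)(C(C)C)C(C)C)c(C(=O)CC(=O)C(F)(F)F)c1OCc1ccc(O[Si](C(C)C)(C(C)C)C(C)C)cc1O[Si](C(C)C)(C(C)C)C(C)C | intermediate
23 | 2-diazo-1-{2-[2,4-bis(triisopropylsilyloxy)benzyloxy]-3-[(2R)-5-methyl-2-(prop-1-en-2-yl)-5-(triethylsilyloxy)hexyl]-4,6-bis(triisopropylsilyloxy)phenyl}ethan-1-one | C=C(C)[C@H](CCC(C)(C)O[Si](CC)(CC)CC)Cc1c(O[Si](C(C)C)(C(C)C)C(C)C)cc(O[Si](C(C)C)(C(C)C)C(C)C)c(C(=O)C=[N+]=[N-])c1OCc1ccc(O[Si](C(C)C)(C(C)C)C(C)C)cc1O[Si](C(C)C)(C(C)C)C(C)C | intermediate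
24 | (2S)-2-[2,4-bis(triisopropylsilyloxy)phenyl]-8-[(2R)-5-methyl-2-(prop-1-en-2-yl)-5-(triethylsilyloxy)hexyl]-5,7-bis(triisopropylsilyloxy)-2,3-dihydro-4H-chromen-4-one | C=C(C)[C@H](CCC(C)(C)O[Si](CC)(CC)CC)Cc1c(O[Si](C(C)C)(C(C)C)C(C)C)cc(O[Si](C(C)C)(C(C)C)C(C)C)c2c1O[C@H](c1ccc(O[Si](C(C)C)(C(C)C)C(C)C)cc1O[Si](C(C)C)(C(C)C)C(C)C)CC2=O | intermediate
25 | norkurarinol | C=C(C)[C@H](CCC(C)(C)O)Cc1c(O)cc(O)c2c1O[C@H](c1ccc(O)cc1O)CC2=O | target

**Step count**
- Total step count: 15.
- Longest linear sequence: 10 steps (steps 1–6, then 12–15).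

**Steps most likely to fail**

**Step 14.**
- What may go wrong: O1 may attack the carbenoid, followed by a [1,2]-shift of the benzyl group. The catalyst may also discriminate poorly between the two benzylic hydrogens.
- Fallback: ring C is closed at O1–C2 instead of C2–C3. It sets out from 14 and 16.
- A Claisen–Schmidt condensation mediated by LiN(SiMe3)2 in THF (−78 °C to rt) should give (E)-1-[2-hydroxy-3-iodo-4,6-bis(triisopropylsilyloxy)phenyl]-3-[2,4-bis(triisopropylsilyloxy)phenyl]prop-2-en-1-one F1.
- A quinine- or quinidine-derived bifunctional thiourea (the pseudoenantiomer that delivers 2S) in toluene then promotes the asymmetric intramolecular oxa-Michael addition to (2S)-2-[2,4-bis(triisopropylsilyloxy)phenyl]-8-iodo-5,7-bis(triisopropylsilyloxy)-2,3-dihydro-4H-chromen-4-one F2.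
- Negishi coupling of this iodide with zinc reagent 19 under the catalyst of step 12 comes back to the route at 24, where a minor C2 epimer is again a separable diastereomer.

**Step 12.**
- What may go wrong: oxidative addition and transmetalation may be slow at a carbon–iodine bond flanked by two bulky oxygen substituents. β-Hydride elimination from the alkylpalladium species or protodezincation could then take over.
- Fallback: the order of fragment union is changed. It sets out from 14 and 19.
- The coupling is run on the free, hydrogen-bonded phenol, whose iodide has only a hydroxyl group on one side, by slow addition of 19 to 14 with Pd(OAc)2/SPhos. This should give 1-{2-hydroxy-3-[(2R)-5-methyl-2-(prop-1-en-2-yl)-5-(triethylsilyloxy)hexyl]-4,6-bis(triisopropylsilyloxy)phenyl}ethan-1-one F3.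
- Mitsunobu etherification of this phenol with 17 (PPh3, DIAD, THF) comes back to the route at 20.

**Step 11.**
- What may go wrong: the hindered, hydrogen-bonded phenol may attack the alkoxyphosphonium ion only sluggishly. The activated benzylic alcohol would then be consumed by the hydrazide anion or lost by ionisation.
- Fallback: a Williamson alkylation with a preformed phenoxide. It sets out from 17.
- CBr4/PPh3 in CH2Cl2 at 0 °C converts 17 into 2,4-bis(triisopropylsilyloxy)benzyl bromide F4, which is used at once.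
- The potassium phenoxide of 14 (K2CO3, acetone, rt) displaces the bromide and comes back to the route at 18.

**Further compounds**
F1 | step 14 | (E)-1-[2-hydroxy-3-iodo-4,6-bis(triisopropylsilyloxy)phenyl]-3-[2,4-bis(triisopropylsilyloxy)phenyl]prop-2-en-1-one | O=C(/C=C/c1ccc(O[Si](C(C)C)(C(C)C)C(C)C)cc1O[Si](C(C)C)(C(C)C)C(C)C)c1c(O)c(I)c(O[Si](C(C)C)(C(C)C)C(C)C)cc1O[Si](C(C)C)(C(C)C)C(C)C
F2 | step 14 | (2S)-2-[2,4-bis(triisopropylsilyloxy)phenyl]-8-iodo-5,7-bis(triisopropylsilyloxy)-2,3-dihydro-4H-chromen-4-one | Ic1c(O[Si](C(C)C)(C(C)C)C(C)C)cc(O[Si](C(C)C)(C(C)C)C(C)C)c2c1O[C@H](c1ccc(O[Si](C(C)C)(C(C)C)C(C)C)cc1O[Si](C(C)C)(C(C)C)C(C)C)CC2=O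
F3 | step 12 | 1-{2-hydroxy-3-[(2R)-5-methyl-2-(prop-1-en-2-yl)-5-(triethylsilyloxy)hexyl]-4,6-bis(triisopropylsilyloxy)phenyl}ethan-1-one | C=C(C)[C@H](CCC(C)(C)O[Si](CC)(CC)CC)Cc1c(O[Si](C(C)C)(C(C)C)C(C)C)cc(O[Si](C(C)C)(C(C)C)C(C)C)c(C(C)=O)c1O
F4 | step 11 | 2,4-bis(triisopropylsilyloxy)benzyl bromide | BrCc1ccc(O[Si](C(C)C)(C(C)C)C(C)C)cc1O[Si](C(C)C)(C(C)C)C(C)C
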